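**Plan**

1. The target is numbered as an isochroman-1-one: C1 lactone carbonyl, O2, C3 the (R) centre carrying the 11-hydroxyundecyl chain, C4 benzylic CH2, C6–OMe, C8–OH. After unmasking (8-O-methyl, O-benzyl), the retrosynthesis cuts C8a–C1 and O2–C3 together, which removes C1(=O)–O2 as CO2. It then cuts the C4–aryl bond and the C3–chain bond back to epichlorohydrin.
2. Enabling feature: in the lactone ring (C1, O2, C3, C4, C4a, C8a) the unit C1(=O)–O2 is a CO2 molecule bridging arene carbon C8a and sp3 carbon C3. C8a can be made a carbanion (C–Br to C–Li) and C3 an electrophile (secondary sulfonate). CO2 is electrophilic at carbon and, once captured, nucleophilic at oxygen.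
3. Forward: a C10 Grignard reagent and (S)-epichlorohydrin give the (S)-epoxide, and the aryl Grignard reagent opens it. Bromination at the future C8a and tosylation at the future C3 follow. The only ring, the δ-lactone, then closes by Br–Li exchange, CO2 capture and invertive lactonisation. BCl3 finally frees the 8-OH and the primary alcohol.
4. Stereochemistry: the single centre comes from (S)-epichlorohydrin, is carried untouched to the (S)-tosylate, and is inverted once, stereospecifically, in the key step to give (3R).

Key step: step 6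

Remark: 10-bromodecan-1-ol, (S)-epichlorohydrin and 1-bromo-3,5-dimethoxybenzene are taken as commercial.

**Route**

Step 1
Reactants: 1 10-bromodecan-1-ol
Product: 2 benzyl 10-bromodecyl ether
Conditions: BnOC(=NH)CCl3 (1.2 equiv), TfOH (5 mol%), CH2Cl2/cyclohexane, 0 °C → rt
Reagents that add atoms: benzyl 2,2,2-trichloroacetimidate, ClC(Cl)(Cl)C(=N)OCc1ccccc1
Why: Acid-catalysed O-benzylation with a trichloroacetimidate runs without base, so the primary bromide is untouched and no Williamson self-alkylation can occur.

Step 2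
Reactants: 2 benzyl 10-bromodecyl ether; 3 (S)-epichlorohydrin
Product: 6 (2S)-2-[11-(benzyloxy)undecyl]oxirane, via Grignard reagent 4 (not isolated), via (S)-chlorohydrin 5 (not isolated)
Conditions: Mg, THF, 40 °C; CuI (5 mol%), 3, THF, −40 → 0 °C; then 4 M aq. NaOH, rt (same flask)
Reagents that add atoms: magnesium, [Mg] (held only in intermediate 4)
Why: Copper-catalysed Grignard opening of the epoxide at its unsubstituted carbon gives chlorohydrin 5, and hydroxide then closes the new oxirane by intramolecular Williamson displacement of chloride; no bond to the stereocentre is made or broken, so the (S) centre of 3 is carried over.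

Step 3
Reactants: 6 (2S)-2-[11-(benzyloxy)undecyl]oxirane; 7 1-bromo-3,5-dimethoxybenzene
Product: 9 (2S)-13-(benzyloxy)-1-(3,5-dimethoxyphenyl)tridecan-2-ol, via arylmagnesium bromide 8 (not isolated)
Conditions: Mg, THF, reflux (from 7); CuI (10 mol%), 6, THF, −30 °C → rt; 1 M HCl work-up
Reagents that add atoms: magnesium, [Mg] (held only in intermediate 8)
Why: Cu(I)-catalysed aryl Grignard opening of a monosubstituted epoxide is an SN2 attack at the terminal CH2, which forms the aryl–C4 bond and leaves the (S) carbinol centre untouched.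

Step 4
Reactants: 9 (2S)-13-(benzyloxy)-1-(3,5-dimethoxyphenyl)tridecan-2-ol
Product: 10 (2S)-13-(benzyloxy)-1-(2-bromo-3,5-dimethoxyphenyl)tridecan-2-ol
Conditions: NBS (1.0 equiv), MeCN, 0 °C, dark
Reagents that add atoms: N-bromosuccinimide, O=C1CCC(=O)N1Br
Why: Electrophilic aromatic bromination of the 3,5-dimethoxyphenyl ring should go to the position ortho to the alkyl chain and para to a methoxy group (the two such positions are equivalent), because the site between the two methoxy groups is more hindered and the unactivated benzyl ring and the alcohol do not react.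

Step 5
Reactants: 10 (2S)-13-(benzyloxy)-1-(2-bromo-3,5-dimethoxyphenyl)tridecan-2-ol
Product: 11 (2S)-13-(benzyloxy)-1-(2-bromo-3,5-dimethoxyphenyl)tridecan-2-yl 4-methylbenzenesulfonate
Conditions: TsCl (1.5 equiv), Et3N, DMAP (10 mol%), CH2Cl2, 0 °C → rt
Reagents that add atoms: 4-toluenesulfonyl chloride, Cc1ccc(cc1)S(=O)(=O)Cl
Why: O-sulfonylation of a secondary alcohol does not break the C–O bond, so the (S) configuration is retained while the carbinol carbon becomes an electrophile.

Step 6
Reactants: 11 (2S)-13-(benzyloxy)-1-(2-bromo-3,5-dimethoxyphenyl)tridecan-2-yl 4-methylbenzenesulfonate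
Product: 14 (3R)-3-[11-(benzyloxy)undecyl]-6,8-dimethoxy-3,4-dihydro-1H-isochromen-1-one, via aryllithium 12 (not isolated), via lithium carboxylate 13 (not isolated)
Conditions: n-BuLi (1.05 equiv), THF, −90 °C, 5 min; CO2 (g), −90 °C → rt; then DMF, 60 °C
Reagents that add atoms: carbon dioxide, O=C=O; n-butyllithium, [Li]CCCC (lithium held only in intermediates 12 and 13)
Why: Bromine–lithium exchange at −90 °C (Parham-type generation of an aryllithium beside an internal electrophile) should give 12 faster than any attack on the sulfonate; CO2 is then captured at the aryl carbon to give benzoate 13, and on warming in DMF the carboxylate oxygen displaces the secondary tosylate intramolecularly, so that C8a–C1 and O2–C3 are both made in one flask with CO2 as the two-atom linchpin. The closest known reaction types are the Parham carboxylation of ortho-functionalised aryllithiums and the invertive displacement of secondary sulfonates by carboxylates (lactonisation by O-alkylation). The only ring formed, the six-membered lactone (C1, O2, C3, C4, C4a, C8a), closes in the 6-exo-tet mode. The C3 centre is set by the backside trajectory of this SN2 step, which the tether allows without strain, so the (S)-tosylate should give the (3R)-lactone stereospecifically. The step needs chemoselectivity (exchange before attack on the tosylate, substitution instead of E2 towards the conjugated styrene), which is secured by the low temperature and immediate CO2 quench, the weak basicity of the carboxylate and the high effective molarity of the ortho carboxylate; the regiochemistry is fixed by the bromine, and the benzyl and methyl ethers are inert.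

Step 7
Reactants: 14 (3R)-3-[11-(benzyloxy)undecyl]-6,8-dimethoxy-3,4-dihydro-1H-isochromen-1-one
Product: 15 (3R)-8-hydroxy-3-(11-hydroxyundecyl)-6-methoxy-3,4-dihydro-1H-isochromen-1-one
Conditions: BCl3 (4 equiv), CH2Cl2, −78 → 0 °C; H2O quench
Reagents that add atoms: none
Why: BCl3 should cleave only the peri (C8) methyl ether, through a six-membered boron chelate with the lactone carbonyl, and also the primary benzyl ether (Lewis acid-mediated ether cleavage), while the non-chelated 6-OMe, the lactone and the C3 centre stay untouched.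

**Compound list**

1 | 10-bromodecan-1-ol | OCCCCCCCCCCBr | starting material
2 | benzyl 10-bromodecyl ether | BrCCCCCCCCCCOCc1ccccc1 | intermediate
3 | (S)-epichlorohydrin, (2S)-2-(chloromethyl)oxirane | ClC[C@@H]1CO1 | starting material
4 | [10-(benzyloxy)decyl]magnesium bromide | Br[Mg]CCCCCCCCCCOCc1ccccc1 | intermediate
5 | (2S)-13-(benzyloxy)-1-chlorotridecan-2-ol | ClC[C@@H](O)CCCCCCCCCCCOCc1ccccc1 | intermediate
6 | (2S)-2-[11-(benzyloxy)undecyl]oxirane | c1ccccc1COCCCCCCCCCCC[C@H]1CO1 | intermediate
7 | 1-bromo-3,5-dimethoxybenzene | COc1cc(Br)cc(OC)c1 | starting material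
8 | (3,5-dimethoxyphenyl)magnesium bromide | COc1cc([Mg]Br)cc(OC)c1 | intermediate
9 | (2S)-13-(benzyloxy)-1-(3,5-dimethoxyphenyl)tridecan-2-ol | COc1cc(OC)cc(C[C@@H](O)CCCCCCCCCCCOCc2ccccc2)c1 | intermediate
10 | (2S)-13-(benzyloxy)-1-(2-bromo-3,5-dimethoxyphenyl)tridecan-2-ol | COc1cc(OC)c(Br)c(C[C@@H](O)CCCCCCCCCCCOCc2ccccc2)c1 | intermediate
11 | (2S)-13-(benzyloxy)-1-(2-bromo-3,5-dimethoxyphenyl)tridecan-2-yl 4-methylbenzenesulfonate | COc1cc(OC)c(Br)c(C[C@@H](OS(=O)(=O)c2ccc(C)cc2)CCCCCCCCCCCOCc3ccccc3)c1 | intermediate
12 | {2-[(2S)-13-(benzyloxy)-2-(tosyloxy)tridecyl]-4,6-dimethoxyphenyl}lithium | COc1cc(OC)c([Li])c(C[C@@H](OS(=O)(=O)c2ccc(C)cc2)CCCCCCCCCCCOCc3ccccc3)c1 | intermediate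
13 | lithium 2-[(2S)-13-(benzyloxy)-2-(tosyloxy)tridecyl]-4,6-dimethoxybenzoate | COc1cc(OC)c(C(=O)[O-])c(C[C@@H](OS(=O)(=O)c2ccc(C)cc2)CCCCCCCCCCCOCc3ccccc3)c1.[Li+] | intermediate
14 | (3R)-3-[11-(benzyloxy)undecyl]-6,8-dimethoxy-3,4-dihydro-1H-isochromen-1-one | COc1cc(OC)c2c(c1)C[C@@H](CCCCCCCCCCCOCc3ccccc3)OC2=O | intermediate
15 | (3R)-8-hydroxy-3-(11-hydroxyundecyl)-6-methoxy-3,4-dihydro-1H-isochromen-1-one | COc1cc(O)c2c(c1)C[C@@H](CCCCCCCCCCCO)OC2=O | target

**Count and risks**

Total step count: 7. Longest linear sequence: 7 steps (1 → 2 → 6 → 9 → 10 → 11 → 14 → 15); 3 and 7 enter as commercial materials.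

Steps most likely to fail:

1. Step 6. The sulfonate may be consumed before carboxylation (attack or elimination by butyllithium or by the aryllithium), or E2 elimination towards the conjugated styrene may compete with ring closure during the carboxylate displacement. The fallback sets out from 10 and returns at 14; it inverts the centre first and then uses the alcohol oxygen as the ring oxygen. Mitsunobu reaction of 10 with 4-nitrobenzoic acid (PPh3, DIAD, THF) should give the inverted ester (2R)-13-(benzyloxy)-1-(2-bromo-3,5-dimethoxyphenyl)tridecan-2-yl 4-nitrobenzoate F1. Methanolysis (K2CO3, MeOH) should give the bromo alcohol (2R)-13-(benzyloxy)-1-(2-bromo-3,5-dimethoxyphenyl)tridecan-2-ol F2. Treatment with n-BuLi (2.2 equiv, THF, −78 °C) and then CO2 should give, after acidification, the hydroxy acid 2-[(2R)-13-(benzyloxy)-2-hydroxytridecyl]-4,6-dimethoxybenzoic acid F3, which lactonises with retention (TsOH cat., toluene) to 14.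

2. Step 4. Regiocontrol of the bromination may be poor (attack between the two methoxy groups, or a second bromination). The fallback sets out from 9 and returns at 14, replacing the halogen by a formyl group that deactivates the ring after one substitution. Tosylation of 9 (TsCl, Et3N, DMAP) should give (2S)-13-(benzyloxy)-1-(3,5-dimethoxyphenyl)tridecan-2-yl 4-methylbenzenesulfonate F4. Vilsmeier–Haack formylation (POCl3, DMF, 0 °C → rt; aq. NaOAc) with the bulkier chloroiminium electrophile should give the aldehyde (2S)-13-(benzyloxy)-1-(2-formyl-3,5-dimethoxyphenyl)tridecan-2-yl 4-methylbenzenesulfonate F5. Pinnick oxidation (NaClO2, NaH2PO4, 2-methyl-2-butene, t-BuOH/H2O) should give the acid 2-[(2S)-13-(benzyloxy)-2-(tosyloxy)tridecyl]-4,6-dimethoxybenzoic acid F6. K2CO3 in DMF at 50 °C should then close the lactone with inversion to 14.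

3. Step 7. Cleavage of the benzyl ether may be incomplete at the temperature that spares the 6-methoxy group, or the second methyl ether may be lost on forcing. The fallback sets out from 14 and returns at 15, separating the two deprotections. Hydrogenolysis (H2, Pd/C, EtOAc) should give (3R)-3-(11-hydroxyundecyl)-6,8-dimethoxy-3,4-dihydro-1H-isochromen-1-one F7. Chelation-controlled demethylation of the C8 methyl ether alone (AlCl3, CH2Cl2, 0 °C → rt) should then give 15.

**Further compounds**

F1 | step 6 | (2R)-13-(benzyloxy)-1-(2-bromo-3,5-dimethoxyphenyl)tridecan-2-yl 4-nitrobenzoate | COc1cc(OC)c(Br)c(C[C@H](OC(=O)c2ccc(cc2)[N+](=O)[O-])CCCCCCCCCCCOCc3ccccc3)c1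
F2 | step 6 | (2R)-13-(benzyloxy)-1-(2-bromo-3,5-dimethoxyphenyl)tridecan-2-ol | COc1cc(OC)c(Br)c(C[C@H](O)CCCCCCCCCCCOCc2ccccc2)c1
F3 | step 6 | 2-[(2R)-13-(benzyloxy)-2-hydroxytridecyl]-4,6-dimethoxybenzoic acid | COc1cc(OC)c(C(=O)O)c(C[C@H](O)CCCCCCCCCCCOCc2ccccc2)c1
F4 | step 4 | (2S)-13-(benzyloxy)-1-(3,5-dimethoxyphenyl)tridecan-2-yl 4-methylbenzenesulfonate | COc1cc(OC)cc(C[C@@H](OS(=O)(=O)c2ccc(C)cc2)CCCCCCCCCCCOCc3ccccc3)c1
F5 | step 4 | (2S)-13-(benzyloxy)-1-(2-formyl-3,5-dimethoxyphenyl)tridecan-2-yl 4-methylbenzenesulfonate | COc1cc(OC)c(C=O)c(C[C@@H](OS(=O)(=O)c2ccc(C)cc2)CCCCCCCCCCCOCc3ccccc3)c1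
F6 | step 4 | 2-[(2S)-13-(benzyloxy)-2-(tosyloxy)tridecyl]-4,6-dimethoxybenzoic acid | COc1cc(OC)c(C(=O)O)c(C[C@@H](OS(=O)(=O)c2ccc(C)cc2)CCCCCCCCCCCOCc3ccccc3)c1
F7 | step 7 | (3R)-3-(11-hydroxyundecyl)-6,8-dimethoxy-3,4-dihydro-1H-isochromen-1-one | COc1cc(OC)c2c(c1)C[C@@H](CCCCCCCCCCCO)OC2=O
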